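**Retrosynthetic overview**
1. Disconnections: C5–C6 (alkenylalane + aldehyde), C1–C2 (alkenylalane + benzylic bromide), C12–C13 (acid chloride + prenylstannane); both ketones are unmasked together at the end.
2. C6–C15 half: meso cis-2,6-dimethylcyclohexanone is desymmetrised by a chiral lithium amide (sets C11). Ozonolysis of the enol silane then opens the ring to (2R)-2-methyl-6-oxoheptanoic acid, which keeps all eight carbons (C7–C12 and both methyls).
3. The methyl ketone becomes the terminal alkyne (C6≡C7), later methylaluminated to the 6E olefin; the acid becomes the prenyl carbinol.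
4. Arene half: symmetric 4-methoxy-2,6-dimethylphenol; one of its two equivalent methyls is brominated and becomes C1; the 2E olefin comes from methylalumination of but-3-yn-1-ol.
5. No ring is built: the arene is bought, and the only ring event is the opening of the cyclohexanone.

Assumption: 1 is the pure cis (meso) isomer, separated from the commercial cis/trans mixture, and the (R,R)-amide is taken to give the (R)-enol ether by analogy with 4-substituted cyclohexanones; if the sense is opposite, the (S,S)-amide is used.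

**Step 1**
Reactants: 1 cis-2,6-dimethylcyclohexanone
Product: 3 trimethyl{[(6R)-2,6-dimethylcyclohex-1-en-1-yl]oxy}silane, via lithium enolate 2 (not isolated)
Conditions: (R,R)-bis(1-phenylethyl)amine, n-BuLi, THF, −78 °C; Me3SiCl (in situ quench), 1, −100 → −78 °C
Reagents that add atoms: chlorotrimethylsilane, C[Si](C)(C)Cl
Why: Enantioselective deprotonation (desymmetrisation with a chiral lithium amide, internal Me3SiCl quench): the amide removes one of the two enantiotopic axial α-hydrogens of the meso ketone, so the untouched α-carbon becomes the (R) stereocentre (later C11), expected in about 90% ee.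

**Step 2**
Reactants: 3 trimethyl{[(6R)-2,6-dimethylcyclohex-1-en-1-yl]oxy}silane
Product: 5 (2R)-2-methyl-6-oxoheptanoic acid, via silyl ester 4 (not isolated)
Conditions: O3, CH2Cl2/MeOH, −78 °C; Me2S, −78 °C → rt
Reagents that add atoms: ozone, [O-][O+]=O
Why: Ozonolysis of the tetrasubstituted silyl enol ether cleaves the only C=C bond to give the methyl ketone (C7) and, through the silyl ester, the acid (C12) under non-basic conditions that leave the α-stereocentre untouched.

**Step 3**
Reactants: 5 (2R)-2-methyl-6-oxoheptanoic acid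
Product: 7 (2R)-2-methylhept-6-ynoic acid, via enol phosphate 6 (not isolated)
Conditions: LiN(iPr)2 (2.1 equiv), THF, −78 °C; ClP(O)(OEt)2 (1.05 equiv); LiN(iPr)2 (2.3 equiv), −78 → 0 °C; aq. HCl
Reagents that add atoms: none
Why: Negishi ketone-to-alkyne conversion: the lithium carboxylate shields the α-stereocentre while the kinetic methyl-side enolate is O-phosphorylated and the enol phosphate undergoes E2 elimination to the terminal alkyne.

**Step 4**
Reactants: 7 (2R)-2-methylhept-6-ynoic acid
Product: 9 (6R)-2,6-dimethylundec-2-en-10-yn-5-one, via acid chloride 8 (not isolated)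
Conditions: (COCl)2, DMF (cat.), CH2Cl2, 0 °C → rt, evaporate; Bu3SnCH2CH=CMe2, PdCl2(PPh3)2 (3 mol %), THF, 55 °C
Reagents that add atoms: tributyl(3-methylbut-2-en-1-yl)stannane, CCCC[Sn](CCCC)(CCCC)CC=C(C)C
Why: Acid chloride formation then Migita–Kosugi–Stille acylation: the acylpalladium chloride takes the prenyl group from tin and reductive elimination occurs at the unsubstituted allyl terminus, giving the linear β,γ-unsaturated ketone without base, so C11 is not epimerised.

**Step 5**
Reactants: 9 (6R)-2,6-dimethylundec-2-en-10-yn-5-one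
Product: 10 (6R)-2,6-dimethylundec-2-en-10-yn-5-ol
Conditions: NaBH4, MeOH, −20 °C
Reagents that add atoms: none
Why: Hydride reduction masks the ketone as a carbinol so that it survives AlMe3; the new carbinol centre is uncontrolled and irrelevant because it is oxidised again in step 11.

**Step 6**
Reactants: 11 4-methoxy-2,6-dimethylphenol
Product: 12 tert-butyl(4-methoxy-2,6-dimethylphenoxy)dimethylsilane
Conditions: TBSCl, imidazole, DMF, 40 °C
Reagents that add atoms: tert-butyl(chloro)dimethylsilane, CC(C)(C)[Si](C)(C)Cl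
Why: Silyl ether formation protects the electron-rich phenol against NBS, AlMe3 and the periodinane used later.

**Step 7**
Reactants: 12 tert-butyl(4-methoxy-2,6-dimethylphenoxy)dimethylsilane
Product: 13 [2-(bromomethyl)-4-methoxy-6-methylphenoxy](tert-butyl)dimethylsilane
Conditions: NBS (1.0 equiv), AIBN (cat.), PhCF3, 80 °C
Reagents that add atoms: N-bromosuccinimide, O=C1CCC(=O)N1Br
Why: Wohl–Ziegler benzylic bromination with one equivalent of NBS functionalises one of the two equivalent methyl groups (radical chain in a non-polar solvent keeps ring bromination down), giving the carbon that becomes C1.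

**Step 8**
Reactants: 14 but-3-yn-1-ol; 13 [2-(bromomethyl)-4-methoxy-6-methylphenoxy](tert-butyl)dimethylsilane
Product: 16 (3E)-5-(2-{[tert-butyl(dimethyl)silyl]oxy}-5-methoxy-3-methylphenyl)-3-methylpent-3-en-1-ol, via alkenylalane 15 (not isolated)
Conditions: AlMe3 (2.5 equiv), Cp2ZrCl2 (0.25 equiv), CH2Cl2, 0 °C → rt; evaporate excess AlMe3; 13, Pd(PPh3)4 (5 mol %), THF, rt; aq. NH4Cl
Reagents that add atoms: trimethylaluminium, C[Al](C)C
Why: Negishi Zr-catalysed carboalumination adds Me and Al syn across the terminal alkyne (Me on the internal carbon), and Pd-catalysed cross-coupling of the alkenylalane with the benzylic bromide proceeds with retention, which fixes the 2E double bond.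

**Step 9**
Reactants: 16 (3E)-5-(2-{[tert-butyl(dimethyl)silyl]oxy}-5-methoxy-3-methylphenyl)-3-methylpent-3-en-1-ol
Product: 17 (3E)-5-(2-{[tert-butyl(dimethyl)silyl]oxy}-5-methoxy-3-methylphenyl)-3-methylpent-3-enal
Conditions: Dess–Martin periodinane, NaHCO3, CH2Cl2, 0 °C; used crude at once
Reagents that add atoms: none
Why: Buffered Dess–Martin oxidation gives the β,γ-unsaturated aldehyde without moving the double bond into conjugation.

**Step 10**
Reactants: 10 (6R)-2,6-dimethylundec-2-en-10-yn-5-ol; 17 (3E)-5-(2-{[tert-butyl(dimethyl)silyl]oxy}-5-methoxy-3-methylphenyl)-3-methylpent-3-enal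
Product: 19 (2E,6E,11R)-1-(2-{[tert-butyl(dimethyl)silyl]oxy}-5-methoxy-3-methylphenyl)-3,7,11,15-tetramethylhexadeca-2,6,14-triene-5,12-diol, via alkenylalane 18 (not isolated)
Conditions: 10, AlMe3 (3 equiv), Cp2ZrCl2 (0.3 equiv), CH2Cl2, rt; evaporate excess AlMe3; 17, CH2Cl2/Et2O, −78 → −20 °C; aq. NH4Cl
Reagents that add atoms: trimethylaluminium, C[Al](C)C
Why: Negishi carboalumination of the terminal alkyne (syn, Me on C7) sets the 6E olefin and 1,2-addition of the alkenylalane to the aldehyde forms the C5–C6 bond; the C5 carbinol centre is uncontrolled and is removed in step 11.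

**Step 11**
Reactants: 19 (2E,6E,11R)-1-(2-{[tert-butyl(dimethyl)silyl]oxy}-5-methoxy-3-methylphenyl)-3,7,11,15-tetramethylhexadeca-2,6,14-triene-5,12-diol
Product: 20 (2E,6E,11R)-1-(2-{[tert-butyl(dimethyl)silyl]oxy}-5-methoxy-3-methylphenyl)-3,7,11,15-tetramethylhexadeca-2,6,14-triene-5,12-dione
Conditions: Dess–Martin periodinane (3 equiv), NaHCO3, CH2Cl2, 0 °C → rt
Reagents that add atoms: none
Why: Double Dess–Martin oxidation under buffered conditions converts both secondary alcohols into ketones without conjugating the β,γ-double bonds or epimerising C11.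

**Step 12**
Reactants: 20 (2E,6E,11R)-1-(2-{[tert-butyl(dimethyl)silyl]oxy}-5-methoxy-3-methylphenyl)-3,7,11,15-tetramethylhexadeca-2,6,14-triene-5,12-dione
Product: 21 (2E,6E,11R)-1-(2-hydroxy-5-methoxy-3-methylphenyl)-3,7,11,15-tetramethylhexadeca-2,6,14-triene-5,12-dione
Conditions: Bu4NF/AcOH (1:1), THF, 0 °C
Reagents that add atoms: none
Why: Fluoride desilylation of the aryl silyl ether, buffered with acetic acid, frees the phenol while the base-sensitive β,γ-unsaturated ketones and C11 stay intact.

**Compound list**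
1 | cis-2,6-dimethylcyclohexanone (meso, 2R,6S) | O=C1[C@H](C)CCC[C@@H]1C | starting material
2 | lithium (6R)-2,6-dimethylcyclohex-1-en-1-olate | C[C@@H]1CCCC(C)=C1[O-].[Li+] | intermediate
3 | trimethyl{[(6R)-2,6-dimethylcyclohex-1-en-1-yl]oxy}silane | C[C@@H]1CCCC(C)=C1O[Si](C)(C)C | intermediate
4 | trimethylsilyl (2R)-2-methyl-6-oxoheptanoate | CC(=O)CCC[C@@H](C)C(=O)O[Si](C)(C)C | intermediate
5 | (2R)-2-methyl-6-oxoheptanoic acid | CC(=O)CCC[C@@H](C)C(=O)O | intermediate
6 | (2R)-6-[(diethoxyphosphoryl)oxy]-2-methylhept-6-enoic acid (lithium salt in the flask) | C=C(CCC[C@@H](C)C(=O)O)OP(=O)(OCC)OCC | intermediate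
7 | (2R)-2-methylhept-6-ynoic acid | C#CCCC[C@@H](C)C(=O)O | intermediate
8 | (2R)-2-methylhept-6-ynoyl chloride | C#CCCC[C@@H](C)C(=O)Cl | intermediate
9 | (6R)-2,6-dimethylundec-2-en-10-yn-5-one | C#CCCC[C@@H](C)C(=O)CC=C(C)C | intermediate
10 | (6R)-2,6-dimethylundec-2-en-10-yn-5-ol (both C5 epimers) | C#CCCC[C@@H](C)C(O)CC=C(C)C | intermediate
11 | 4-methoxy-2,6-dimethylphenol | COc1cc(C)c(O)c(C)c1 | starting material
12 | tert-butyl(4-methoxy-2,6-dimethylphenoxy)dimethylsilane | COc1cc(C)c(O[Si](C)(C)C(C)(C)C)c(C)c1 | intermediate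
13 | [2-(bromomethyl)-4-methoxy-6-methylphenoxy](tert-butyl)dimethylsilane | COc1cc(C)c(O[Si](C)(C)C(C)(C)C)c(CBr)c1 | intermediate
14 | but-3-yn-1-ol | C#CCCO | starting material
15 | [(1E)-4-[(dimethylalumanyl)oxy]-2-methylbut-1-en-1-yl]dimethylalumane | C[Al](C)/C=C(\C)CCO[Al](C)C | intermediate
16 | (3E)-5-(2-{[tert-butyl(dimethyl)silyl]oxy}-5-methoxy-3-methylphenyl)-3-methylpent-3-en-1-ol | COc1cc(C)c(O[Si](C)(C)C(C)(C)C)c(C/C=C(\C)CCO)c1 | intermediate
17 | (3E)-5-(2-{[tert-butyl(dimethyl)silyl]oxy}-5-methoxy-3-methylphenyl)-3-methylpent-3-enal | COc1cc(C)c(O[Si](C)(C)C(C)(C)C)c(C/C=C(\C)CC=O)c1 | intermediate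
18 | [(1E,6R)-7-[(dimethylalumanyl)oxy]-2,6,10-trimethylundeca-1,9-dien-1-yl]dimethylalumane | C[Al](C)/C=C(\C)CCC[C@@H](C)C(O[Al](C)C)CC=C(C)C | intermediate
19 | (2E,6E,11R)-1-(2-{[tert-butyl(dimethyl)silyl]oxy}-5-methoxy-3-methylphenyl)-3,7,11,15-tetramethylhexadeca-2,6,14-triene-5,12-diol (C5 and C12 epimers) | COc1cc(C)c(O[Si](C)(C)C(C)(C)C)c(C/C=C(\C)CC(O)/C=C(\C)CCC[C@@H](C)C(O)CC=C(C)C)c1 | intermediate
20 | (2E,6E,11R)-1-(2-{[tert-butyl(dimethyl)silyl]oxy}-5-methoxy-3-methylphenyl)-3,7,11,15-tetramethylhexadeca-2,6,14-triene-5,12-dione | COc1cc(C)c(O[Si](C)(C)C(C)(C)C)c(C/C=C(\C)CC(=O)/C=C(\C)CCC[C@@H](C)C(=O)CC=C(C)C)c1 | intermediate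
21 | (2E,6E,11R)-1-(2-hydroxy-5-methoxy-3-methylphenyl)-3,7,11,15-tetramethylhexadeca-2,6,14-triene-5,12-dione | COc1cc(C)c(O)c(C/C=C(\C)CC(=O)/C=C(\C)CCC[C@@H](C)C(=O)CC=C(C)C)c1 | target

**Step count**
Total: 12 steps. Longest linear sequence: 8 steps (steps 1–5, then 10–12); the arene branch is steps 6–9.

**Steps most likely to fail**

Step 3 (ketone to alkyne on the free keto acid): the carboxylate may be phosphorylated, the internal enolate may compete, and excess amide base could touch C11. Fallback, setting out from 5 and returning at 7: 5 is esterified with Me3SiCHN2 to methyl (2R)-2-methyl-6-oxoheptanoate F1. The kinetic enol triflate methyl (2R)-2-methyl-6-{[(trifluoromethyl)sulfonyl]oxy}hept-6-enoate F2 is made with KN(SiMe3)2 and PhNTf2 at −78 °C. Elimination with wet Bu4NF in DMF gives methyl (2R)-2-methylhept-6-ynoate F3, and LiOH in THF/water at 0 °C returns 7.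

Step 4 (acyl Stille with the prenylstannane): branched (1,1-dimethylallyl) ketone, decarbonylation or conjugation of the product could intervene. Fallback, setting out from 7 and returning at 10: 7 is reduced with LiAlH4 to (2R)-2-methylhept-6-yn-1-ol F4 and oxidised (Swern) to (2R)-2-methylhept-6-ynal F5, used crude. Corey–Chaykovsky methylenation (trimethylsulfonium iodide, n-BuLi) gives 2-[(2R)-hept-6-yn-2-yl]oxirane F6. Opening at the terminal carbon with 2-methylprop-1-enylmagnesium bromide (3 equiv, the first deprotonating the alkyne) and CuI (10 mol %) gives 10 directly.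

Step 10 (alkenylalane addition to the enolisable β,γ-unsaturated aldehyde): enolisation, conjugation of 17 or methyl transfer may compete. Fallback, setting out from 10 and returning at 19: the alkenylalane 18 is quenched with I2 to give (6R,10E)-11-iodo-2,6,10-trimethylundeca-2,10-dien-5-ol F7. F7 is then joined to 17 in a Nozaki–Hiyama–Kishi reaction (CrCl2, NiCl2 (cat.), DMSO/THF, rt), which tolerates the free hydroxyl and the enolisable aldehyde, to give 19.

**Further compounds**
F1 | step 3 | methyl (2R)-2-methyl-6-oxoheptanoate | CC(=O)CCC[C@@H](C)C(=O)OC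
F2 | step 3 | methyl (2R)-2-methyl-6-{[(trifluoromethyl)sulfonyl]oxy}hept-6-enoate | C=C(CCC[C@@H](C)C(=O)OC)OS(=O)(=O)C(F)(F)F
F3 | step 3 | methyl (2R)-2-methylhept-6-ynoate | C#CCCC[C@@H](C)C(=O)OC
F4 | step 4 | (2R)-2-methylhept-6-yn-1-ol | C#CCCC[C@@H](C)CO
F5 | step 4 | (2R)-2-methylhept-6-ynal | C#CCCC[C@@H](C)C=O
F6 | step 4 | 2-[(2R)-hept-6-yn-2-yl]oxirane | C#CCCC[C@@H](C)C1CO1
F7 | step 10 | (6R,10E)-11-iodo-2,6,10-trimethylundeca-2,10-dien-5-ol | I/C=C(\C)CCC[C@@H](C)C(O)CC=C(C)C
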